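**Retrosynthetic overview**
- Feature: the target is one unbranched C13 chain, OCH2-(C2 to C5 of ring A)-(C2 to C5 of ring B)-C≡C-CH2-CH2O. C2 to C5 of ring A (the thiophene with CH2O on C2 and ring B on C5) are a conjugated diyne plus one sulfur and two hydrogens.
- Last disconnections: the two acyl C-O bonds, isovalerate first and then senecioate. The two alcohols stay distinguishable because one is free and the other is a TIPS ether from step 2 onward.
- Key disconnection: both S-C bonds of ring A (S-C2 and S-C5), leading back to a thienyl penta-2,4-diynol and sodium sulfide.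
- Diynol: a Cadiot-Chodkiewicz C(sp)-C(sp) bond joins a 2-ethynylthiophene to bromopropargyl alcohol. The ethynyl group comes from the aldehyde (Ohira-Bestmann) and the butynyl arm from a Sonogashira coupling.
- Ring order: ring B is bought as 5-bromothiophene-2-carbaldehyde; ring A is the only ring built, in step 6.

Key step: step 6

Remark on the chemistry: the target has no stereocentre and no double bond capable of E/Z isomerism, so no configuration has to be set. Only the transient enyne thiolate of the key step has a defined (Z) geometry.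

**Step 1**
Reactants: 1 5-bromothiophene-2-carbaldehyde; 2 but-3-yn-1-ol
Product: 3 5-(4-hydroxybut-1-yn-1-yl)thiophene-2-carbaldehyde
Conditions: Pd(PPh3)2Cl2 (2 mol %), CuI (4 mol %), Et3N, THF, rt to 45 °C, Ar
Reagents that add atoms: none
Why: Sonogashira coupling, in which the formyl group at the other alpha position activates the C-Br bond toward oxidative addition and the Pd/Cu/amine system tolerates both the aldehyde and the free primary alcohol.

**Step 2**
Reactants: 3 5-(4-hydroxybut-1-yn-1-yl)thiophene-2-carbaldehyde; 4 chlorotriisopropylsilane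
Product: 5 5-[4-(triisopropylsilyloxy)but-1-yn-1-yl]thiophene-2-carbaldehyde
Conditions: TIPSCl, imidazole, DMF, 0 °C to rt
Reagents that add atoms: chlorotriisopropylsilane 4, CC(C)[Si](Cl)(C(C)C)C(C)C
Why: Imidazole-promoted silylation of an unhindered primary alcohol, with the bulky TIPS ether chosen because it must outlast K2CO3 in methanol, aqueous butylamine and warm alkaline sulfide.

**Step 3**
Reactants: 5 5-[4-(triisopropylsilyloxy)but-1-yn-1-yl]thiophene-2-carbaldehyde; 6 dimethyl (1-diazo-2-oxopropyl)phosphonate
Product: 7 2-ethynyl-5-[4-(triisopropylsilyloxy)but-1-yn-1-yl]thiophene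
Conditions: 6, K2CO3, MeOH-THF, 0 °C to rt; product used promptly
Reagents that add atoms: dimethyl (1-diazo-2-oxopropyl)phosphonate 6, COP(=O)(OC)C(=[N+]=[N-])C(C)=O
Why: Seyferth-Gilbert homologation in its Ohira-Bestmann form, where methanolysis of the acetyl group frees the diazomethylphosphonate anion, which olefinates the non-enolisable aldehyde and, after loss of N2 and a 1,2-hydrogen shift, leaves the terminal alkyne under conditions too mild to touch the TIPS ether or the internal alkyne.

**Step 4**
Reactants: 8 prop-2-yn-1-ol; 9 N-bromosuccinimide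
Product: 10 3-bromoprop-2-yn-1-ol
Conditions: NBS, AgNO3 (10 mol %), acetone, rt, dark; passed through a silica pad, not distilled
Reagents that add atoms: N-bromosuccinimide 9, O=C1CCC(=O)N1Br
Why: Silver-catalysed electrophilic bromination of a terminal alkyne by way of its silver acetylide, a standard entry to 1-bromoalkynes that leaves the primary alcohol alone.

**Step 5**
Reactants: 7 2-ethynyl-5-[4-(triisopropylsilyloxy)but-1-yn-1-yl]thiophene; 10 3-bromoprop-2-yn-1-ol
Product: 11 5-{5-[4-(triisopropylsilyloxy)but-1-yn-1-yl]thiophen-2-yl}penta-2,4-diyn-1-ol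
Conditions: CuCl (10 mol %), NH2OH·HCl (cat.), 30% aq n-BuNH2, Et2O, 0 °C, slow addition of 10
Reagents that add atoms: none
Why: Cadiot-Chodkiewicz coupling, in which the copper acetylide of the fairly acidic thienylacetylene 7 takes up bromoalkyne 10, hydroxylamine keeps copper in the monovalent state so that oxidative homocoupling is held back, and the free hydroxyl and the TIPS ether are both tolerated.

**Step 6**
Reactants: 11 5-{5-[4-(triisopropylsilyloxy)but-1-yn-1-yl]thiophen-2-yl}penta-2,4-diyn-1-ol; 12 sodium sulfide (used as the nonahydrate)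
Product: 14 {5'-[4-(triisopropylsilyloxy)but-1-yn-1-yl]-2,2'-bithiophen-5-yl}methanol, via sodium Z-enyne thiolate 13 (not isolated)
Conditions: Na2S·9H2O (3 equiv), MeOCH2CH2OH, 70 °C, degassed, Ar
Reagents that add atoms: sodium sulfide 12, [Na+].[Na+].[S-2]
Why: Water of hydration turns sulfide into hydrosulfide, which adds in a trans sense to an outer carbon of the diyne (drawn for the CH2OH-bearing carbon, from which the developing negative charge can spread through the second triple bond toward ring B), so that in thiolate 13 sulfur sits cis to the remaining alkyne. The thiolate sulfur then attacks the distal alkyne carbon, the one bonded to ring B, in a 5-endo-dig closure, and protonation of the resulting thienyl anion by the protic solvent gives aromatic ring A with its new S-C2 and S-C5 bonds. First attack at the opposite diyne terminus would lead to the same thiophene, so the regiochemistry of the opening addition is of no consequence. The closest known reaction type is the conversion of 1,3-diynes, hexa-2,4-diyne-1,6-diol and 1,4-di(thiophen-2-yl)butadiyne among them, into 2,5-disubstituted thiophenes with Na2S or NaSH. No stereocentre is created; the selectivity needed is diyne over the lone ring B alkyne, and it rests on the higher electrophilicity of the conjugated diyne and on the absence of any aromatising five-membered closure for an adduct of the isolated alkyne. The protic solvent and moderate temperature level the basicity, which should keep the propargylic CH2 of the side chain from deprotonation and so prevent allene formation or loss of silanolate, and the TIPS ether withstands aqueous alkali.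

**Step 7**
Reactants: 14 {5'-[4-(triisopropylsilyloxy)but-1-yn-1-yl]-2,2'-bithiophen-5-yl}methanol; 15 3-methylbut-2-enoic acid
Product: 16 {5'-[4-(triisopropylsilyloxy)but-1-yn-1-yl]-2,2'-bithiophen-5-yl}methyl 3-methylbut-2-enoate
Conditions: 15, DCC, DMAP (10 mol %), CH2Cl2, 0 °C to rt
Reagents that add atoms: 3-methylbut-2-enoic acid 15, CC(C)=CC(=O)O
Why: Steglich esterification, whose near-neutral carbodiimide/DMAP activation avoids both acid-promoted ionisation of the electron-rich bithienylmethanol and the vinylketene pathway of acid chloride plus amine base, which would move the double bond out of conjugation.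

**Step 8**
Reactants: 16 {5'-[4-(triisopropylsilyloxy)but-1-yn-1-yl]-2,2'-bithiophen-5-yl}methyl 3-methylbut-2-enoate
Product: 17 [5'-(4-hydroxybut-1-yn-1-yl)-2,2'-bithiophen-5-yl]methyl 3-methylbut-2-enoate
Conditions: TBAF, AcOH (equimolar), THF, 0 °C to rt
Reagents that add atoms: none
Why: Fluoride-induced desilylation driven by the strong Si-F bond, with acetic acid protonating the released alkoxide and tempering the basicity of fluoride so that the thenylic senecioate is neither cleaved nor transferred.

**Step 9**
Reactants: 17 [5'-(4-hydroxybut-1-yn-1-yl)-2,2'-bithiophen-5-yl]methyl 3-methylbut-2-enoate; 18 3-methylbutanoyl chloride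
Product: 19 target, {5'-[4-(3-methylbutanoyloxy)but-1-yn-1-yl]-2,2'-bithiophen-5-yl}methyl 3-methylbut-2-enoate
Conditions: 18, pyridine, DMAP (cat.), CH2Cl2, 0 °C
Reagents that add atoms: 3-methylbutanoyl chloride 18, CC(C)CC(=O)Cl
Why: Acylation of an unhindered primary alcohol by a saturated acid chloride under nucleophilic catalysis, fast at low temperature and harmless to the senecioate, the alkyne and both thiophenes.

**Compound list**
1 | 5-bromothiophene-2-carbaldehyde | O=Cc1ccc(Br)s1 | starting material
2 | but-3-yn-1-ol | C#CCCO | starting material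
3 | 5-(4-hydroxybut-1-yn-1-yl)thiophene-2-carbaldehyde | O=Cc1ccc(C#CCCO)s1 | intermediate
4 | chlorotriisopropylsilane | CC(C)[Si](Cl)(C(C)C)C(C)C | starting material
5 | 5-[4-(triisopropylsilyloxy)but-1-yn-1-yl]thiophene-2-carbaldehyde | O=Cc1ccc(C#CCCO[Si](C(C)C)(C(C)C)C(C)C)s1 | intermediate
6 | dimethyl (1-diazo-2-oxopropyl)phosphonate | COP(=O)(OC)C(=[N+]=[N-])C(C)=O | starting material
7 | 2-ethynyl-5-[4-(triisopropylsilyloxy)but-1-yn-1-yl]thiophene | C#Cc1ccc(C#CCCO[Si](C(C)C)(C(C)C)C(C)C)s1 | intermediate
8 | prop-2-yn-1-ol | C#CCO | starting material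
9 | N-bromosuccinimide | O=C1CCC(=O)N1Br | starting material
10 | 3-bromoprop-2-yn-1-ol | OCC#CBr | intermediate
11 | 5-{5-[4-(triisopropylsilyloxy)but-1-yn-1-yl]thiophen-2-yl}penta-2,4-diyn-1-ol | OCC#CC#Cc1ccc(C#CCCO[Si](C(C)C)(C(C)C)C(C)C)s1 | intermediate
12 | sodium sulfide | [Na+].[Na+].[S-2] | starting material
13 | sodium (Z)-1-hydroxy-5-{5-[4-(triisopropylsilyloxy)but-1-yn-1-yl]thiophen-2-yl}pent-2-en-4-yne-2-thiolate | OC/C([S-])=C/C#Cc1ccc(C#CCCO[Si](C(C)C)(C(C)C)C(C)C)s1.[Na+] | intermediate
14 | {5'-[4-(triisopropylsilyloxy)but-1-yn-1-yl]-2,2'-bithiophen-5-yl}methanol | OCc1ccc(-c2ccc(C#CCCO[Si](C(C)C)(C(C)C)C(C)C)s2)s1 | intermediate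
15 | 3-methylbut-2-enoic acid | CC(C)=CC(=O)O | starting material
16 | {5'-[4-(triisopropylsilyloxy)but-1-yn-1-yl]-2,2'-bithiophen-5-yl}methyl 3-methylbut-2-enoate | CC(C)=CC(=O)OCc1ccc(-c2ccc(C#CCCO[Si](C(C)C)(C(C)C)C(C)C)s2)s1 | intermediate
17 | [5'-(4-hydroxybut-1-yn-1-yl)-2,2'-bithiophen-5-yl]methyl 3-methylbut-2-enoate | CC(C)=CC(=O)OCc1ccc(-c2ccc(C#CCCO)s2)s1 | intermediate
18 | 3-methylbutanoyl chloride | CC(C)CC(=O)Cl | starting material
19 | {5'-[4-(3-methylbutanoyloxy)but-1-yn-1-yl]-2,2'-bithiophen-5-yl}methyl 3-methylbut-2-enoate | CC(C)=CC(=O)OCc1ccc(-c2ccc(C#CCCOC(=O)CC(C)C)s2)s1 | target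

**Total step count:** 9
**Longest linear sequence:** 8 steps (steps 1, 2, 3, 5, 6, 7, 8, 9, from compound 1); step 4 is a one-step side branch.

**Steps most likely to fail**

**First, step 6.**
- The sulfide addition may stop at open-chain adducts or run into oligomerisation of the diynol.
- Base may isomerise the diynol before sulfur is taken up.
- Excess sulfide may begin to add to the ring B alkyne.

The fallback gives up the diyne and joins two preformed thiophenes; it sets out from 1 and comes back at 14.
- Suzuki-Miyaura coupling of 1 with thiophen-2-ylboronic acid (Pd(PPh3)4, Na2CO3, DME-H2O, 80 °C) should give 2,2'-bithiophene-5-carbaldehyde F1.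
- The formyl group deactivates its own ring, so NBS (9) in DMF in the dark should brominate the free alpha position of the other ring. This gives 5'-bromo-2,2'-bithiophene-5-carbaldehyde F2.
- Silylation of 2 with 4 and imidazole gives (but-3-yn-1-yloxy)triisopropylsilane F3.
- Sonogashira coupling of F2 with F3 (Pd(PPh3)2Cl2, CuI, Et3N, THF) should give 5'-[4-(triisopropylsilyloxy)but-1-yn-1-yl]-2,2'-bithiophene-5-carbaldehyde F4.
- Reduction of F4 with NaBH4 in MeOH-THF at 0 °C delivers 14.

**Second, step 5.**
- Either partner may homocouple.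
- The sensitive terminal alkyne may decompose before it couples.
- The bromoalkynol may be lost on handling.

The fallback avoids both the terminal alkyne and the bromoalkyne; it sets out from 5 and comes back at 11.
- Ramirez olefination of 5 (CBr4, PPh3, CH2Cl2, 0 °C), the first stage of the Corey-Fuchs sequence, should give 2-(2,2-dibromoethenyl)-5-[4-(triisopropylsilyloxy)but-1-yn-1-yl]thiophene F5.
- F5 is coupled directly with prop-2-yn-1-ol 8 (Pd2(dba)3, tris(4-methoxyphenyl)phosphine, Et3N, DMF, 80 °C). This is the known coupling of 1,1-dibromoalkenes with terminal alkynes. Alkynylation of the trans C-Br bond followed by dehydrobromination gives the unsymmetrical diyne 11.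

**Third, step 8.**
- Silyl cleavage under buffered fluoride may be slow.
- Over a prolonged reaction the thenylic ester may be lost or transferred.

The fallback removes the silyl group before any ester is present and tells the two alcohols apart by oxidation state; it sets out from 14 and comes back at 19.
- TBAF in THF converts 14 into 4-[5'-(hydroxymethyl)-2,2'-bithiophen-5-yl]but-3-yn-1-ol F6.
- MnO2 in CH2Cl2 should oxidise only the activated thenylic alcohol, giving 5'-(4-hydroxybut-1-yn-1-yl)-2,2'-bithiophene-5-carbaldehyde F7.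
- Acylation of F7 with 18 and pyridine gives 4-(5'-formyl-2,2'-bithiophen-5-yl)but-3-yn-1-yl 3-methylbutanoate F8.
- NaBH4 in MeOH-THF at 0 °C reduces the aldehyde to 4-[5'-(hydroxymethyl)-2,2'-bithiophen-5-yl]but-3-yn-1-yl 3-methylbutanoate F9.
- Steglich esterification of F9 with 15 (DCC, DMAP, CH2Cl2) gives 19.

**Further compounds**
F1 | step 6 | 2,2'-bithiophene-5-carbaldehyde | O=Cc1ccc(-c2cccs2)s1
F2 | step 6 | 5'-bromo-2,2'-bithiophene-5-carbaldehyde | O=Cc1ccc(-c2ccc(Br)s2)s1
F3 | step 6 | (but-3-yn-1-yloxy)triisopropylsilane | C#CCCO[Si](C(C)C)(C(C)C)C(C)C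
F4 | step 6 | 5'-[4-(triisopropylsilyloxy)but-1-yn-1-yl]-2,2'-bithiophene-5-carbaldehyde | O=Cc1ccc(-c2ccc(C#CCCO[Si](C(C)C)(C(C)C)C(C)C)s2)s1
F5 | step 5 | 2-(2,2-dibromoethenyl)-5-[4-(triisopropylsilyloxy)but-1-yn-1-yl]thiophene | BrC(Br)=Cc1ccc(C#CCCO[Si](C(C)C)(C(C)C)C(C)C)s1
F6 | step 8 | 4-[5'-(hydroxymethyl)-2,2'-bithiophen-5-yl]but-3-yn-1-ol | OCc1ccc(-c2ccc(C#CCCO)s2)s1
F7 | step 8 | 5'-(4-hydroxybut-1-yn-1-yl)-2,2'-bithiophene-5-carbaldehyde | O=Cc1ccc(-c2ccc(C#CCCO)s2)s1
F8 | step 8 | 4-(5'-formyl-2,2'-bithiophen-5-yl)but-3-yn-1-yl 3-methylbutanoate | O=Cc1ccc(-c2ccc(C#CCCOC(=O)CC(C)C)s2)s1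
F9 | step 8 | 4-[5'-(hydroxymethyl)-2,2'-bithiophen-5-yl]but-3-yn-1-yl 3-methylbutanoate | OCc1ccc(-c2ccc(C#CCCOC(=O)CC(C)C)s2)s1
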